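**Plan**

- Retrosynthetic cuts, in order: the aryl O–C(=O) bond of the tiglate; both bonds from the oxirane CH2 (C3–C2 and C3–O1), leading back to an aryl acyloxymethyl ketone and a one-carbon sulfur ylide; the CH2–O bond of the isovalerate; the aryl–C(=O) bond.
- Feature used: the oxirane (O1, C2, C3) is a terminal 2,2-disubstituted epoxide. C2 is quaternary (aryl ring and CH2O-isovalerate arm) and C3 is a bare CH2, so one ylide carbon added to the C=O of ArC(=O)CH2O-isovalerate supplies C3 and closes the ring.
- Forward order: the side chain is built on 4-methoxy-3-methylphenol by Fries acetylation, double silylation, α-bromination and carboxylate displacement. The oxirane, the only ring formed, closes in step 6. The tiglate goes on last, because an enoate would be cyclopropanated by the ylide.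
- Stereochemistry: the single stereocentre (oxirane C2, R) should come from catalyst-controlled methylene transfer to the Re face of the ketone under LaLi3 tris(binaphthoxide) (trivalent lanthanum). The E-alkene is bought in with tigloyl chloride.

Key step: step 6

Assumption: the sense of induction of the lanthanum–lithium binaphthoxide catalyst with an aryl acyloxymethyl ketone cannot be read off the methyl ketone series, so the enantiomer of binaphthol that delivers the (R)-epoxide is fixed by the first run and the route is written for it.

**Route**

Step 1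
Reactants: 1 4-methoxy-3-methylphenol; 2 acetic anhydride
Product: 3 4-methoxy-3-methylphenyl acetate
Conditions: pyridine, DMAP (cat.), CH2Cl2, 0 °C to rt
Reagents that add atoms: none
Why: DMAP-catalysed O-acylation of a phenol by an anhydride is fast and clean and gives the aryl ester needed for the Fries rearrangement.

Step 2
Reactants: 3 4-methoxy-3-methylphenyl acetate
Product: 5 1-(2-hydroxy-5-methoxy-4-methylphenyl)ethan-1-one, via difluoroboron chelate 4 (not isolated)
Conditions: BF3·OEt2 (3 equiv), AcOH, 100 °C; then H2O/EtOH, 70 °C
Reagents that add atoms: none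
Why: Fries rearrangement, in which BF3 ionises the aryl ester and the acylium is returned ortho to the boron-bound phenolic oxygen, at the carbon para to the ring methyl because the other ortho carbon is wedged between oxygen and methyl and the para position is blocked by OMe, the product being held as chelate 4 until warm aqueous ethanol releases the hydroxy ketone.

Step 3
Reactants: 5 1-(2-hydroxy-5-methoxy-4-methylphenyl)ethan-1-one
Product: 6 tert-butyl[2-(1-{[tert-butyl(dimethyl)silyl]oxy}ethenyl)-4-methoxy-5-methylphenoxy]dimethylsilane
Conditions: TBSOTf (2.5 equiv), Et3N (4 equiv), CH2Cl2, 0 °C to rt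
Reagents that add atoms: tert-butyldimethylsilyl trifluoromethanesulfonate, CC(C)(C)[Si](C)(C)OS(=O)(=O)C(F)(F)F
Why: Silyl triflate with a tertiary amine (Simchen-type silylation) should cap the phenol and trap the methyl ketone as its silyl enol ether in the same flask, giving both the enol nucleophile for clean α-halogenation and the aryl silyl ether that is carried to the end.

Step 4
Reactants: 6 tert-butyl[2-(1-{[tert-butyl(dimethyl)silyl]oxy}ethenyl)-4-methoxy-5-methylphenoxy]dimethylsilane
Product: 7 2-bromo-1-[2-(tert-butyldimethylsilyloxy)-5-methoxy-4-methylphenyl]ethan-1-one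
Conditions: NBS (1.05 equiv), THF, −78 to 0 °C; aq. NaHCO3/Na2S2O3 work-up
Reagents that add atoms: N-bromosuccinimide, O=C1CCC(=O)N1Br
Why: Electrophilic α-bromination of a silyl enol ether, in which the enol carbon takes up bromine from NBS much faster than the electron-rich arene does and the enol silyl group is lost to succinimide, so the bromoketone should form without HBr and with the aryl silyl ether intact.

Step 5
Reactants: 7 2-bromo-1-[2-(tert-butyldimethylsilyloxy)-5-methoxy-4-methylphenyl]ethan-1-one; 8 3-methylbutanoic acid (isovaleric acid)
Product: 9 2-[2-(tert-butyldimethylsilyloxy)-5-methoxy-4-methylphenyl]-2-oxoethyl 3-methylbutanoate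
Conditions: Et3N (1.5 equiv), MeCN, 0 °C to rt
Reagents that add atoms: none
Why: SN2 displacement of a phenacyl bromide by a carboxylate (phenacyl ester formation), fast at room temperature because the adjacent carbonyl activates the CH2–Br bond, under an amine carboxylate too mild to cleave the aryl silyl ether, whose loss would let the phenoxide close to a benzofuranone.

Step 6
Reactants: 9 2-[2-(tert-butyldimethylsilyloxy)-5-methoxy-4-methylphenyl]-2-oxoethyl 3-methylbutanoate; 10 trimethylsulfoxonium iodide
Product: 13 {(2R)-2-[2-(tert-butyldimethylsilyloxy)-5-methoxy-4-methylphenyl]oxiran-2-yl}methyl 3-methylbutanoate, via dimethylsulfoxonium methylide 11 (not isolated), via sulfoxonium betaine 12 (not isolated)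
Conditions: 10, NaH, THF, reflux (ylide solution, 1.3 equiv); then 9, LaLi3(binaphthoxide)3 (5 mol %, trivalent lanthanum, as whichever enantiomer delivers (R)-13), (2,4,6-(MeO)3C6H2)3P=O (5 mol %), 5 Å MS, THF, 0 °C to rt; Et3N-deactivated silica
Reagents that add atoms: none
Why: Proposed new method: the Lewis-acidic trivalent lanthanum centre of the heterobimetallic catalyst should bind the ketone oxygen while a lithium binaphthoxide site, opened up by the phosphine oxide, holds the ylide, so that the ylide carbon of 11 adds to the Re face of the carbonyl (O > CH2O-acyl > aryl) to give lanthanum-bound betaine 12, whose alkoxide then displaces dimethyl sulfoxide from the new CH2, forming the C–C and the C–O bond of the oxirane in one operation. The closest known reaction is the catalytic asymmetric Corey–Chaykovsky epoxidation of aryl and alkyl methyl ketones with this same catalyst system; an acyloxymethyl ketone carrying an ortho-silyloxy aryl group has not been put through it, hence the label. The oxirane closes by 3-exo-tet intramolecular SN2 of the alkoxide on the CH2–S carbon. The new quaternary stereocentre (R) is set in the addition step by the chiral binaphthoxide framework, which has to tell a flat, ortho-substituted aryl group from a slim CH2O-acyl arm, a size difference of the same kind as aryl against methyl. The step needs enantioface selectivity and chemoselectivity for the ketone over the ester and over enolisation: the α-oxygen makes the ketone the most electrophilic carbonyl, the weakly basic sulfoxonium ylide and the low temperature should keep proton transfer and acyl migration slow, the alkyl ester is not expected to acylate this ylide below room temperature, and the phenol is carried as a silyl ether so that no enoate is present to be cyclopropanated. The ylide is limited to 1.3 equiv and the temperature to rt so that the epoxide is not ring-expanded to an oxetane.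

Step 7
Reactants: 13 {(2R)-2-[2-(tert-butyldimethylsilyloxy)-5-methoxy-4-methylphenyl]oxiran-2-yl}methyl 3-methylbutanoate; 14 tigloyl chloride
Product: 16 {(2R)-2-[5-methoxy-4-methyl-2-{[(2E)-2-methylbut-2-enoyl]oxy}phenyl]oxiran-2-yl}methyl 3-methylbutanoate, via tetrabutylammonium phenoxide 15 (not isolated)
Conditions: Bu4NF (1.05 equiv), THF, −20 °C, 10 min; then 14 (1.5 equiv), −20 to 0 °C; Et3N-deactivated silica
Reagents that add atoms: none
Why: Fluoride-induced cleavage of the aryl Si–O bond gives naked phenoxide 15, which should be O-acylated at once by the acid chloride (one-pot desilylation–acylation), with no amine base present to isomerise or deconjugate the tigloyl group and with the oxirane and its stereocentre untouched at −20 °C.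

**Compound list**

1 | 4-methoxy-3-methylphenol | Cc1cc(O)ccc1OC | starting material
2 | acetic anhydride | CC(=O)OC(C)=O | starting material
3 | 4-methoxy-3-methylphenyl acetate | CC(=O)Oc1ccc(OC)c(C)c1 | intermediate
4 | difluoroboron chelate of 5 (2,2-difluoro-6-methoxy-4,7-dimethyl-1,3,2-benzodioxaborinine, boron bridging the phenolic and the carbonyl oxygen; not isolated) | CC1=[O+][B-](F)(F)Oc2cc(C)c(OC)cc12 | intermediate
5 | 1-(2-hydroxy-5-methoxy-4-methylphenyl)ethan-1-one | CC(=O)c1cc(OC)c(C)cc1O | intermediate
6 | tert-butyl[2-(1-{[tert-butyl(dimethyl)silyl]oxy}ethenyl)-4-methoxy-5-methylphenoxy]dimethylsilane | C=C(O[Si](C)(C)C(C)(C)C)c1cc(OC)c(C)cc1O[Si](C)(C)C(C)(C)C | intermediate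
7 | 2-bromo-1-[2-(tert-butyldimethylsilyloxy)-5-methoxy-4-methylphenyl]ethan-1-one | O=C(CBr)c1cc(OC)c(C)cc1O[Si](C)(C)C(C)(C)C | intermediate
8 | 3-methylbutanoic acid (isovaleric acid) | CC(C)CC(=O)O | starting material
9 | 2-[2-(tert-butyldimethylsilyloxy)-5-methoxy-4-methylphenyl]-2-oxoethyl 3-methylbutanoate | CC(C)CC(=O)OCC(=O)c1cc(OC)c(C)cc1O[Si](C)(C)C(C)(C)C | intermediate
10 | trimethylsulfoxonium iodide | C[S+](C)(C)=O.[I-] | starting material
11 | dimethylsulfoxonium methylide (not isolated) | [CH2-][S+](C)(C)=O | intermediate
12 | sulfoxonium betaine, (2S)-2-[2-(tert-butyldimethylsilyloxy)-5-methoxy-4-methylphenyl]-1-(dimethyloxosulfonio)-3-[(3-methylbutanoyl)oxy]propan-2-olate, metal-bound in the flask (not isolated) | Cc1cc(O[Si](C)(C)C(C)(C)C)c(cc1OC)[C@]([O-])(COC(=O)CC(C)C)C[S+](C)(C)=O | intermediate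
13 | {(2R)-2-[2-(tert-butyldimethylsilyloxy)-5-methoxy-4-methylphenyl]oxiran-2-yl}methyl 3-methylbutanoate | Cc1cc(O[Si](C)(C)C(C)(C)C)c(cc1OC)[C@]1(COC(=O)CC(C)C)CO1 | intermediate
14 | tigloyl chloride, (2E)-2-methylbut-2-enoyl chloride | C/C=C(\C)C(=O)Cl | starting material
15 | tetrabutylammonium 4-methoxy-5-methyl-2-[(2R)-2-{[(3-methylbutanoyl)oxy]methyl}oxiran-2-yl]phenolate (not isolated) | CCCC[N+](CCCC)(CCCC)CCCC.[O-]c1cc(C)c(OC)cc1[C@]1(COC(=O)CC(C)C)CO1 | intermediate
16 | {(2R)-2-[5-methoxy-4-methyl-2-{[(2E)-2-methylbut-2-enoyl]oxy}phenyl]oxiran-2-yl}methyl 3-methylbutanoate (CNP0108422.1) | C/C=C(\C)C(=O)Oc1cc(C)c(OC)cc1[C@]1(COC(=O)CC(C)C)CO1 | target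

**Step count and risks**

Total step count: 7. Longest linear sequence: 7 steps (from 1 to 16).

Steps most likely to fail:

1. Step 6 (labelled step). The basic ylide may enolise the α-acyloxy ketone and set off acyl migration, the ylide may be acylated by the ester or attack silicon, or the catalyst may discriminate the two carbonyl faces poorly next to the ortho-silyloxy group. The fallback uses known chemistry, sets out from 9 and comes back at 13. Non-basic Takai–Lombardo methylenation of 9 (Zn, CH2Br2, TiCl4, THF/CH2Cl2, 0 °C to rt), which leaves esters alone, should give 2-[2-(tert-butyldimethylsilyloxy)-5-methoxy-4-methylphenyl]prop-2-en-1-yl 3-methylbutanoate F1. Reductive removal of the isovalerate (iBu2AlH, CH2Cl2, −78 °C) gives 2-[2-(tert-butyldimethylsilyloxy)-5-methoxy-4-methylphenyl]prop-2-en-1-ol F2. Sharpless asymmetric epoxidation (Ti(OiPr)4, L-(+)-diethyl tartrate, tBuOOH, 4 Å MS, CH2Cl2, −20 °C) should, by the usual facial rule for primary allylic alcohols, give {(2S)-2-[2-(tert-butyldimethylsilyloxy)-5-methoxy-4-methylphenyl]oxiran-2-yl}methanol F3. Steglich esterification of F3 with 8 (DCC, DMAP, CH2Cl2, 0 °C) returns to 13; the descriptor changes from S to R only because the acylated arm then outranks the ring CH2.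

2. Step 7. The free phenoxide may live long enough to take over the neighbouring isovaleryl group or to open the oxirane, and wet fluoride may hydrolyse the acid chloride before it acylates. The fallback sets out from 13 and comes back at 16, separating the two events. Buffered desilylation (Bu4NF/AcOH 1:1, THF, 0 °C) should give the neutral phenol {(2R)-2-(2-hydroxy-5-methoxy-4-methylphenyl)oxiran-2-yl}methyl 3-methylbutanoate F4, which is isolated. F4 is then acylated with 14 under nucleophilic catalysis (pyridine, DMAP cat., CH2Cl2, 0 °C) to give 16.

3. Step 2. The acyl group may be delivered to the wrong ring carbon (the crowded ortho position, or ortho to OMe after intermolecular transfer), and the methyl ether may be partly cleaved by the hot Lewis acid. The fallback sets out from 1 and comes back at 5, building the acetyl group in stages. Magnesium-mediated ortho-formylation of 1 (MgCl2, Et3N, paraformaldehyde, MeCN, reflux) should give 2-hydroxy-5-methoxy-4-methylbenzaldehyde F5. Addition of MeMgBr (2.5 equiv, THF, 0 °C) gives racemic 2-(1-hydroxyethyl)-4-methoxy-5-methylphenol F6. Benzylic oxidation of F6 (MnO2, CH2Cl2, rt) gives 5.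

Further compounds
F1 | step 6 | 2-[2-(tert-butyldimethylsilyloxy)-5-methoxy-4-methylphenyl]prop-2-en-1-yl 3-methylbutanoate | C=C(COC(=O)CC(C)C)c1cc(OC)c(C)cc1O[Si](C)(C)C(C)(C)C
F2 | step 6 | 2-[2-(tert-butyldimethylsilyloxy)-5-methoxy-4-methylphenyl]prop-2-en-1-ol | C=C(CO)c1cc(OC)c(C)cc1O[Si](C)(C)C(C)(C)C
F3 | step 6 | {(2S)-2-[2-(tert-butyldimethylsilyloxy)-5-methoxy-4-methylphenyl]oxiran-2-yl}methanol | Cc1cc(O[Si](C)(C)C(C)(C)C)c(cc1OC)[C@]1(CO)CO1
F4 | step 7 | {(2R)-2-(2-hydroxy-5-methoxy-4-methylphenyl)oxiran-2-yl}methyl 3-methylbutanoate | Cc1cc(O)c(cc1OC)[C@]1(COC(=O)CC(C)C)CO1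
F5 | step 2 | 2-hydroxy-5-methoxy-4-methylbenzaldehyde | O=Cc1cc(OC)c(C)cc1O
F6 | step 2 | 2-(1-hydroxyethyl)-4-methoxy-5-methylphenol (racemic) | CC(O)c1cc(OC)c(C)cc1O
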